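Assumption: (R)-2-methylbutanoic acid (≥98% ee) is taken as a catalogue chemical. From the SMILES, both stereocentres are read as R (acyl α-carbon and C2 of the dihydrofuran).

**Retrosynthetic overview**
1. Cut the ArCH2–pyrone bridge: dihydrobenzofuran acylphloroglucinol + 4-hydroxy-2-pyrone + one CH2 (Mannich / pyrone-methide coupling, last step).
2. Open the dihydrofuran ring to a C-prenyl acylphloroglucinol: one-step enantioselective Pd(II) dehydrogenative cyclisation (prenyl → 2-isopropenyl-dihydrofuran), copying the oxidative cyclase step without an epoxide/alcohol/dehydration detour.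
3. Prenyl acylphloroglucinol ⇒ phloroglucinol + (R)-2-methylbutanoic acid (C-acylation) + prenyl bromide (C-prenylation, as the prenyltransferase does).
4. Pyrone ⇒ pentan-3-one enol silane + malonyl dichloride (C-acylation, then enol-lactonisation of a triketide equivalent).
5. Ring order: benzene ring bought; dihydrofuran ring (step 3); pyrone ring (step 5, separate branch); bridge (step 6).

**Route**

Step 1
Reactants: 1 phloroglucinol (benzene-1,3,5-triol, anhydrous); 2 (R)-2-methylbutanoic acid
Product: 4 (2R)-2-methyl-1-(2,4,6-trihydroxyphenyl)butan-1-one, via (R)-2-methylbutanoyl chloride 3 (not isolated)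
Conditions: 2, (COCl)2 (1.0 equiv), cat. DMF, CH2Cl2, 0 → 25 °C, N2 purge; then add to 1, AlCl3 (4 equiv), CH2Cl2–PhNO2, 0 → 25 °C; ice/1 M HCl
Reagents that add atoms: oxalyl chloride, O=C(Cl)C(=O)Cl (gives the Cl of 3 only; no atom of it stays in 4)
Why: Friedel–Crafts acylation of the symmetric, electron-rich triol stops at the chelated mono-ketone; no new stereocentre is formed, and the α-centre of 2 is carried through by keeping the acylation at or below 25 °C.

Step 2
Reactants: 4 (2R)-2-methyl-1-(2,4,6-trihydroxyphenyl)butan-1-one; 5 prenyl bromide (1-bromo-3-methylbut-2-ene)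
Product: 6 (2R)-2-methyl-1-[2,4,6-trihydroxy-3-(3-methylbut-2-en-1-yl)phenyl]butan-1-one
Conditions: 5 (0.9 equiv), 10% aq KOH (2 equiv), 0 °C, 2 h; then 1 M HCl; recover unreacted 4
Reagents that add atoms: none
Why: C-alkylation of the ambident phloroglucinolate in water (the chemical counterpart of aromatic prenyl transfer) gives one regioisomer because the two free ring carbons are equivalent; the α-centre is not enolised because the ketone is a vinylogous carboxylate in the phenolate.

Step 3
Reactants: 6 (2R)-2-methyl-1-[2,4,6-trihydroxy-3-(3-methylbut-2-en-1-yl)phenyl]butan-1-one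
Product: 7 (2R)-1-[(2R)-4,6-dihydroxy-2-(prop-1-en-2-yl)-2,3-dihydro-1-benzofuran-5-yl]-2-methylbutan-1-one
Conditions: Pd(OCOCF3)2 (10 mol %), (R,R)-iPr-boxax [(R)-2,2'-bis((4R)-4-isopropyl-4,5-dihydrooxazol-2-yl)-1,1'-binaphthyl] (20 mol %), p-benzoquinone (2 equiv), MeOH, 40 °C
Reagents that add atoms: none
Why: Proposed new method: an enantioselective Wacker-type oxidative cyclisation in which the most acidic, non-chelated 4-OH (para to the acyl group; the two ortho-OH are engaged with the C=O) binds cationic Pd(II) as phenoxide, 5-exo oxypalladation of the prenyl alkene puts Pd on the tertiary carbon, and β-hydride elimination from a methyl group releases the isopropenyl group and Pd(0), which benzoquinone reoxidises; the C2 centre is set in the oxypalladation by the C2-symmetric bis(oxazoline) ligand (the R,R antipode is the one predicted by analogy to give 2R; if the first run gives 2S the mirror-image ligand is used); the closest known reactions are the Pd(II)/boxax/benzoquinone cyclisation of 2-(2,3-dimethylbut-2-enyl)phenols to 2-isopropenyl-2-methyl-dihydrobenzofurans in >90% ee and the racemic Pd(OAc)2 cyclisation of 2-prenylphenol to 2-isopropenyl-2,3-dihydrobenzofuran.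

Step 4
Reactants: 8 pentan-3-one
Product: 9 (Z)-trimethyl(pent-2-en-3-yloxy)silane (Z-major E/Z mixture, used as such; geometry is lost in step 5)
Conditions: TMSOTf (1.05 equiv), Et3N (1.2 equiv), CH2Cl2, 0 °C; pentane extraction, distillation
Reagents that add atoms: trimethylsilyl trifluoromethanesulfonate, C[Si](C)(C)OS(=O)(=O)C(F)(F)F
Why: Soft enolisation with O-silylation of a symmetric ketone, so only one constitutional enol silane can form; no stereocentre is involved.

Step 5
Reactants: 9 (Z)-trimethyl(pent-2-en-3-yloxy)silane; 10 malonyl dichloride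
Product: 12 6-ethyl-4-hydroxy-5-methyl-2H-pyran-2-one, via 4-methyl-3,5-dioxoheptanoyl chloride 11 (not isolated)
Conditions: 10 (1.0 equiv), Et2O, −78 → 25 °C, 12 h; filter the precipitated pyrone
Reagents that add atoms: none
Why: C-acylation of the enol silane by one acid chloride (loss of TMSCl) gives a triketide-type 3,5-diketo acid chloride, whose enol oxygen closes onto the second acid chloride (enol-lactonisation) to the aromatic 4-hydroxy-2-pyrone, the same closure the polyketide synthase performs.

Step 6
Reactants: 12 6-ethyl-4-hydroxy-5-methyl-2H-pyran-2-one; 13 Eschenmoser's salt (N,N-dimethylmethyleneiminium iodide); 7 (2R)-1-[(2R)-4,6-dihydroxy-2-(prop-1-en-2-yl)-2,3-dihydro-1-benzofuran-5-yl]-2-methylbutan-1-one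
Product: 16 3-{[(2R)-4,6-dihydroxy-5-[(2R)-2-methylbutanoyl]-2-(prop-1-en-2-yl)-2,3-dihydro-1-benzofuran-7-yl]methyl}-6-ethyl-4-hydroxy-5-methyl-2H-pyran-2-one, via Mannich base 14 (not isolated), via pyrone methide 15 (not isolated)
Conditions: 12 (1.1 equiv), 13 (1.05 equiv), MeCN, 25 °C, 1 h; then 7 (1.0 equiv), 55 °C, 6 h
Reagents that add atoms: none
Why: Mannich reaction at pyrone C3, thermal loss of dimethylamine to the 3-methylene-pyrandione, and Friedel–Crafts-type conjugate addition by C7 of 7 (its only free ring carbon) forge the methylene bridge under near-neutral conditions; no stereocentre is formed and neither existing centre nor the acid-sensitive allylic ether is touched.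

**Compound list**
1 | phloroglucinol (benzene-1,3,5-triol) | Oc1cc(O)cc(O)c1 | starting material
2 | (R)-2-methylbutanoic acid | CC[C@@H](C)C(=O)O | starting material
3 | (R)-2-methylbutanoyl chloride | CC[C@@H](C)C(=O)Cl | intermediate (not isolated)
4 | (2R)-2-methyl-1-(2,4,6-trihydroxyphenyl)butan-1-one | CC[C@@H](C)C(=O)c1c(O)cc(O)cc1O | intermediate
5 | prenyl bromide (1-bromo-3-methylbut-2-ene) | CC(C)=CCBr | starting material
6 | (2R)-2-methyl-1-[2,4,6-trihydroxy-3-(3-methylbut-2-en-1-yl)phenyl]butan-1-one | CC[C@@H](C)C(=O)c1c(O)cc(O)c(CC=C(C)C)c1O | intermediate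
7 | (2R)-1-[(2R)-4,6-dihydroxy-2-(prop-1-en-2-yl)-2,3-dihydro-1-benzofuran-5-yl]-2-methylbutan-1-one | C=C(C)[C@H]1Cc2c(O)c(C(=O)[C@H](C)CC)c(O)cc2O1 | intermediate
8 | pentan-3-one | CCC(=O)CC | starting material
9 | (Z)-trimethyl(pent-2-en-3-yloxy)silane | C/C=C(/CC)O[Si](C)(C)C | intermediate
10 | malonyl dichloride | O=C(Cl)CC(=O)Cl | starting material
11 | 4-methyl-3,5-dioxoheptanoyl chloride | CCC(=O)C(C)C(=O)CC(=O)Cl | intermediate (not isolated)
12 | 6-ethyl-4-hydroxy-5-methyl-2H-pyran-2-one | CCc1oc(=O)cc(O)c1C | intermediate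
13 | Eschenmoser's salt (N,N-dimethylmethyleneiminium iodide) | C=[N+](C)C.[I-] | starting material
14 | 3-[(dimethylamino)methyl]-6-ethyl-4-hydroxy-5-methyl-2H-pyran-2-one (Mannich base) | CCc1oc(=O)c(CN(C)C)c(O)c1C | intermediate (not isolated)
15 | 6-ethyl-5-methyl-3-methylidene-2H-pyran-2,4(3H)-dione (pyrone methide) | CCC1=C(C)C(=O)C(=C)C(=O)O1 | intermediate (not isolated)
16 | 3-{[(2R)-4,6-dihydroxy-5-[(2R)-2-methylbutanoyl]-2-(prop-1-en-2-yl)-2,3-dihydro-1-benzofuran-7-yl]methyl}-6-ethyl-4-hydroxy-5-methyl-2H-pyran-2-one | C=C(C)[C@H]1Cc2c(O)c(C(=O)[C@H](C)CC)c(O)c(Cc3c(O)c(C)c(CC)oc3=O)c2O1 | target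

**Step count**
Total: 6 steps. Longest linear sequence: 4 steps (1 → 2 → 3 → 6); the pyrone branch is 2 steps (4 → 5) before the convergent step 6.

**Steps most likely to fail, with fallbacks**

Step 3 (most at risk). Four things can go wrong:
- closure through the 2-OH instead of the 4-OH;
- 6-endo closure to the 2,2-dimethylchromene, or aromatisation to the benzofuran;
- Pd sequestered by the o-hydroxyaryl ketone chelate, or benzoquinone attacking the free ring carbon;
- insufficient or reversed facial selectivity, giving the 2S epimer, which is hard to separate because the acyl stereocentre is remote.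

The fallback sets out from 6 and comes back at 7, replacing oxypalladation by epoxide opening. Compound 6 is peracetylated (Ac2O, pyridine) to (2R)-2-methyl-1-[2,4,6-triacetoxy-3-(3-methylbut-2-en-1-yl)phenyl]butan-1-one F1. Shi epoxidation with the L-fructose-derived (ent-Shi) ketone and Oxone (buffered MeCN/dimethoxymethane/water, 0 °C) gives (2R)-1-[2,4,6-triacetoxy-3-{[(2S)-3,3-dimethyloxiran-2-yl]methyl}phenyl]-2-methylbutan-1-one F2. K2CO3 in MeOH removes the acetates, and the 4-phenoxide opens the epoxide 5-exo at the secondary carbon with inversion, giving (2R)-1-[(2R)-4,6-dihydroxy-2-(2-hydroxypropan-2-yl)-2,3-dihydro-1-benzofuran-5-yl]-2-methylbutan-1-one F3. Burgess reagent (toluene, 50 °C, syn-elimination towards methyl) then dehydrates the tertiary alcohol to 7.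

Step 2. Mono-C-prenylation competes with O-prenylation and with 3,5- and 3,3-diprenylation, so yields are modest. The fallback sets out from 4 and comes back at 6, delivering the C5 unit by sigmatropic rearrangement instead of direct C-alkylation. The most acidic 4-OH of 4 is alkylated with 3-chloro-3-methylbut-1-yne (K2CO3, KI, cat. CuI, acetone) to (2R)-1-{2,6-dihydroxy-4-[(2-methylbut-3-yn-2-yl)oxy]phenyl}-2-methylbutan-1-one F4. Lindlar semi-hydrogenation gives (2R)-1-{2,6-dihydroxy-4-[(2-methylbut-3-en-2-yl)oxy]phenyl}-2-methylbutan-1-one F5. Aromatic Claisen rearrangement (toluene, 110 °C) transfers the unit with allylic inversion to the equivalent ortho carbons and gives 6.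

Step 6. The pyrone methide can be diverted to the methylene-bis-pyrone, or add sluggishly to the acyl-deactivated arene. The fallback sets out from 7 and comes back at 16 with the polarity of the coupling reversed. Compound 7 is aminomethylated at C7 with Eschenmoser's salt to (2R)-1-[(2R)-7-[(dimethylamino)methyl]-4,6-dihydroxy-2-(prop-1-en-2-yl)-2,3-dihydro-1-benzofuran-5-yl]-2-methylbutan-1-one F6. Heating F6 with 12 (dioxane, 80 °C) generates the ortho-quinone methide of the phloroglucinol, which is trapped by the nucleophilic C3 of the pyrone to give 16.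

**Further compounds**
F1 | step 3 | (2R)-2-methyl-1-[2,4,6-triacetoxy-3-(3-methylbut-2-en-1-yl)phenyl]butan-1-one | CC[C@@H](C)C(=O)c1c(OC(C)=O)cc(OC(C)=O)c(CC=C(C)C)c1OC(C)=O
F2 | step 3 | (2R)-1-[2,4,6-triacetoxy-3-{[(2S)-3,3-dimethyloxiran-2-yl]methyl}phenyl]-2-methylbutan-1-one | CC[C@@H](C)C(=O)c1c(OC(C)=O)cc(OC(C)=O)c(C[C@@H]2OC2(C)C)c1OC(C)=O
F3 | step 3 | (2R)-1-[(2R)-4,6-dihydroxy-2-(2-hydroxypropan-2-yl)-2,3-dihydro-1-benzofuran-5-yl]-2-methylbutan-1-one | CC(C)(O)[C@H]1Cc2c(O)c(C(=O)[C@H](C)CC)c(O)cc2O1
F4 | step 2 | (2R)-1-{2,6-dihydroxy-4-[(2-methylbut-3-yn-2-yl)oxy]phenyl}-2-methylbutan-1-one | CC[C@@H](C)C(=O)c1c(O)cc(OC(C)(C)C#C)cc1O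
F5 | step 2 | (2R)-1-{2,6-dihydroxy-4-[(2-methylbut-3-en-2-yl)oxy]phenyl}-2-methylbutan-1-one | CC[C@@H](C)C(=O)c1c(O)cc(OC(C)(C)C=C)cc1O
F6 | step 6 | (2R)-1-[(2R)-7-[(dimethylamino)methyl]-4,6-dihydroxy-2-(prop-1-en-2-yl)-2,3-dihydro-1-benzofuran-5-yl]-2-methylbutan-1-one | C=C(C)[C@H]1Cc2c(O)c(C(=O)[C@H](C)CC)c(O)c(CN(C)C)c2O1
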